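**Retrosynthetic overview**
1. The epoxide comes last, by peracid epoxidation of the 3E-olefin of a 14-membered 3E,6E-diene; that ring is closed by ring-closing metathesis at C6=C7.
2. The cis-fused α-methylene-γ-lactone arises by translactonisation (O13 to O14) of an α-methylene-δ-lactone. Its C1–C2 bond, C1 stereocentre and exo-methylene come from the key Claisen [3,3] rearrangement of the vinyl ether of a 3-(hydroxymethyl)-5,6-dihydropyran-2-one.
3. The dihydropyranone is made by ring-closing metathesis of a 2-(hydroxymethyl)acrylate of the syn,syn C12–C14 triad, itself from Felkin-selective γ-silyloxyallylstannane addition to the C13 aldehyde.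
4. C12 is set by invertive sp3–sp3 coupling of a linalool-derived Grignard reagent (C7–C11, C8 bought) with ethyl (S)-lactate triflate; C3–C6 are added by isopropenyl addition and allylic Stille vinylation.
5. Ring order: δ-lactone (metathesis), then γ-lactone (translactonisation), then 14-membered carbocycle (metathesis), then epoxide.

**Assumptions (one line each)**
- Numbering is cembrane numbering: ring C1–C14 (C1 ring-fusion CH, C14 lactone O–CH, C13 CHOAc, C12 CHMe, C8 C(Me)OH, C6=C7, C3/C4 epoxide); lactone carbons C15 (α), C16 (=CH2), C17 (C=O). The target is 1S,3R,4R,8S,12S,13R,14R.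
- (S)-(+)-Linalool (coriandrol, from coriander oil) is taken as a commercial material.
- Peripheral peracid attack on the macrocyclic 3E-olefin is assumed to give the (3R,4R)-epoxide; this sense could not be derived with confidence, and the fallback for step 18 corrects the other outcome.

**Route**

Step 1
Reactants: 1 (S)-(+)-linalool
Product: 2 (3S)-3,7-dimethyl-3-(triethylsilyloxy)octa-1,6-diene
Conditions: Et3SiOTf, 2,6-lutidine, CH2Cl2, −78 → 0 °C
Reagents that add atoms: triethylsilyl trifluoromethanesulfonate, CC[Si](CC)(CC)OS(=O)(=O)C(F)(F)F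
Why: Silylation of the tertiary allylic alcohol protects it for the Grignard and thermal steps; C8 is bought with linalool and not touched.

Step 2
Reactants: 2 (3S)-3,7-dimethyl-3-(triethylsilyloxy)octa-1,6-diene
Product: 4 (4S)-4-methyl-4-(triethylsilyloxy)hex-5-en-1-ol, via aldehyde 3 (not isolated)
Conditions: O3 (1 equiv, Sudan Red 7B end point), CH2Cl2/MeOH, −78 °C; then NaBH4, −78 → 0 °C
Reagents that add atoms: ozone, [O-][O+]=O
Why: Chemoselective ozonolysis of the electron-rich trisubstituted olefin over the hindered vinyl group, followed by borohydride reduction of the aldehyde.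

Step 3
Reactants: 4 (4S)-4-methyl-4-(triethylsilyloxy)hex-5-en-1-ol
Product: 5 (3S)-6-chloro-3-methyl-3-(triethylsilyloxy)hex-1-ene
Conditions: PPh3, N-chlorosuccinimide, CH2Cl2, 0 °C → rt
Reagents that add atoms: N-chlorosuccinimide, O=C1CCC(=O)N1Cl
Why: Appel-type chlorination of the primary alcohol; a chloride is chosen so that no nucleophilic bromide or iodide is present in the later triflate coupling.

Step 4
Reactants: 6 ethyl (S)-lactate
Product: 7 ethyl (2S)-2-(trifluoromethylsulfonyloxy)propanoate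
Conditions: Tf2O, 2,6-lutidine, CH2Cl2, −78 → 0 °C
Reagents that add atoms: trifluoromethanesulfonic anhydride, O=S(=O)(OS(=O)(=O)C(F)(F)F)C(F)(F)F
Why: O-Triflation activates the lactate carbon for SN2 displacement without touching the stereocentre.

Step 5
Reactants: 5 (3S)-6-chloro-3-methyl-3-(triethylsilyloxy)hex-1-ene; 7 ethyl (2S)-2-(trifluoromethylsulfonyloxy)propanoate
Product: 9 ethyl (2S,6S)-2,6-dimethyl-6-(triethylsilyloxy)oct-7-enoate, via Grignard reagent 8 (not isolated)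
Conditions: 5, Mg, THF, 50 °C; then 7, ZnCl2 (5 mol%), THF, 0 °C
Reagents that add atoms: none
Why: Zinc-catalysed SN2 alkylation of the α-triflyloxy ester by the alkyl Grignard reagent proceeds with clean inversion, so the lactate stereocentre becomes C12 (S).

Step 6
Reactants: 9 ethyl (2S,6S)-2,6-dimethyl-6-(triethylsilyloxy)oct-7-enoate
Product: 10 (2S,6S)-2,6-dimethyl-6-(triethylsilyloxy)oct-7-enal
Conditions: i-Bu2AlH (1.1 equiv), CH2Cl2, −78 °C; aq. potassium sodium tartrate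
Reagents that add atoms: none
Why: Partial hydride reduction of the ester stops at the aldehyde because the tetrahedral aluminium hemiacetal is stable at −78 °C; the aldehyde is used at once to avoid C12 epimerisation.

Step 7
Reactants: 11 allyl tert-butyldimethylsilyl ether
Product: 13 (Z)-1-(tert-butyldimethylsilyloxy)-3-(tributylstannyl)prop-1-ene, via allyllithium 12 (not isolated)
Conditions: s-BuLi, THF/HMPA, −78 °C; then Bu3SnCl
Reagents that add atoms: tributyltin chloride, CCCC[Sn](Cl)(CCCC)CCCC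
Why: Kinetic deprotonation gives the internally chelated (Z)-oxyallyl anion, which is stannylated at the γ-carbon.

Step 8
Reactants: 10 (2S,6S)-2,6-dimethyl-6-(triethylsilyloxy)oct-7-enal; 13 (Z)-1-(tert-butyldimethylsilyloxy)-3-(tributylstannyl)prop-1-ene
Product: 14 (3R,4R,5S,9S)-3-(tert-butyldimethylsilyloxy)-5,9-dimethyl-9-(triethylsilyloxy)undeca-1,10-dien-4-ol
Conditions: BF3·OEt2, CH2Cl2, −78 °C
Reagents that add atoms: none
Why: Lewis-acid-promoted allylstannane addition through an open transition state gives the syn C13/C14 oxygen pattern and attacks the Felkin–Anh face of the α-methyl aldehyde, so C12 controls C13 (R) and C14 (R); the minor anti-Felkin isomer is removed by chromatography.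

Step 9
Reactants: 14 (3R,4R,5S,9S)-3-(tert-butyldimethylsilyloxy)-5,9-dimethyl-9-(triethylsilyloxy)undeca-1,10-dien-4-ol
Product: 15 (3R,4R,5S,9S)-3-(tert-butyldimethylsilyloxy)-5,9-dimethyl-9-(triethylsilyloxy)undeca-1,10-dien-4-yl acrylate
Conditions: acryloyl chloride, i-Pr2NEt, DMAP (cat.), CH2Cl2, 0 °C
Reagents that add atoms: acryloyl chloride, C=CC(=O)Cl
Why: O-Acylation of the only free hydroxyl brings in C15 and C17 on O13.

Step 10
Reactants: 15 (3R,4R,5S,9S)-3-(tert-butyldimethylsilyloxy)-5,9-dimethyl-9-(triethylsilyloxy)undeca-1,10-dien-4-yl acrylate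
Product: 16 (3R,4R,5S,9S)-3-(tert-butyldimethylsilyloxy)-5,9-dimethyl-9-(triethylsilyloxy)undeca-1,10-dien-4-yl 2-(hydroxymethyl)prop-2-enoate
Conditions: aq. CH2O (37%), DABCO, 1,4-dioxane/H2O, rt
Reagents that add atoms: formaldehyde, C=O
Why: Morita–Baylis–Hillman hydroxymethylation of the acrylate installs C16 as the allylic CH2OH needed for the Claisen step.

Step 11
Reactants: 16 (3R,4R,5S,9S)-3-(tert-butyldimethylsilyloxy)-5,9-dimethyl-9-(triethylsilyloxy)undeca-1,10-dien-4-yl 2-(hydroxymethyl)prop-2-enoate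
Product: 17 (5R,6R)-5-(tert-butyldimethylsilyloxy)-3-(hydroxymethyl)-6-[(2S,6S)-6-methyl-6-(triethylsilyloxy)oct-7-en-2-yl]-5,6-dihydro-2H-pyran-2-one
Conditions: second-generation Grubbs catalyst RuCl2(=CHPh)(PCy3)(H2IMes) (5 mol%), toluene (5 mM), 80 °C
Reagents that add atoms: none
Why: Ring-closing metathesis between the acrylate olefin and the C1 vinyl group forms the six-membered unsaturated lactone (C15=C1); the vinyl group on the quaternary silyloxy carbon is too hindered to take part.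

Step 12
Reactants: 17 (5R,6R)-5-(tert-butyldimethylsilyloxy)-3-(hydroxymethyl)-6-[(2S,6S)-6-methyl-6-(triethylsilyloxy)oct-7-en-2-yl]-5,6-dihydro-2H-pyran-2-one
Product: 19 2-[(4S,5R,6R)-5-(tert-butyldimethylsilyloxy)-3-methylidene-6-[(2S,6S)-6-methyl-6-(triethylsilyloxy)oct-7-en-2-yl]-2-oxooxan-4-yl]acetaldehyde, via allyl vinyl ether 18 (not isolated)
Conditions: Hg(OAc)2 (cat.), ethyl vinyl ether, reflux; concentrate; toluene, BHT (cat.), 120 °C (sealed tube)
Reagents that add atoms: ethyl vinyl ether, C=COCC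
Why: Transvinylation then Claisen [3,3] rearrangement forms the C1–C2 bond and the exo-methylene; the vinyl ether carbon is delivered to the ring face anti to the cis C14–OSi and C13 side chain, which sets C1 (S) trans to O14.

Step 13
Reactants: 19 2-[(4S,5R,6R)-5-(tert-butyldimethylsilyloxy)-3-methylidene-6-[(2S,6S)-6-methyl-6-(triethylsilyloxy)oct-7-en-2-yl]-2-oxooxan-4-yl]acetaldehyde
Product: 21 1-[(4S,5R,6R)-5-(tert-butyldimethylsilyloxy)-3-methylidene-6-[(2S,6S)-6-methyl-6-(triethylsilyloxy)oct-7-en-2-yl]-2-oxooxan-4-yl]-3-methylbut-3-en-2-yl methyl carbonate (both carbinol epimers), via magnesium alkoxide 20 (not isolated)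
Conditions: CH2=C(CH3)MgBr (1.05 equiv), THF, −78 °C; then ClCO2Me, −78 → 0 °C
Reagents that add atoms: isopropenylmagnesium bromide, CC(=C)[Mg]Br; methyl chloroformate, COC(=O)Cl
Why: Grignard 1,2-addition to the aldehyde (far faster than attack on the lactone at −78 °C) with in situ O-acylation of the alkoxide; the new carbinol centre is lost in the next step, so its configuration is irrelevant.

Step 14
Reactants: 21 1-[(4S,5R,6R)-5-(tert-butyldimethylsilyloxy)-3-methylidene-6-[(2S,6S)-6-methyl-6-(triethylsilyloxy)oct-7-en-2-yl]-2-oxooxan-4-yl]-3-methylbut-3-en-2-yl methyl carbonate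
Product: 22 (4S,5R,6R)-5-(tert-butyldimethylsilyloxy)-3-methylidene-4-[(2E)-3-methylhexa-2,5-dien-1-yl]-6-[(2S,6S)-6-methyl-6-(triethylsilyloxy)oct-7-en-2-yl]oxan-2-one
Conditions: Bu3SnCH=CH2, Pd2(dba)3 (2.5 mol%), DMF, 40 °C
Reagents that add atoms: tributyl(vinyl)stannane, C=C[Sn](CCCC)(CCCC)CCCC
Why: Allylic Stille coupling through the π-allylpalladium complex places the vinyl group on the unsubstituted terminus (C5), and the preferred syn-allyl geometry gives the (E)-trisubstituted C3=C4 olefin.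

Step 15
Reactants: 22 (4S,5R,6R)-5-(tert-butyldimethylsilyloxy)-3-methylidene-4-[(2E)-3-methylhexa-2,5-dien-1-yl]-6-[(2S,6S)-6-methyl-6-(triethylsilyloxy)oct-7-en-2-yl]oxan-2-one
Product: 24 (4S,5R)-5-[(1R,2S,6S)-1,6-dihydroxy-2,6-dimethyloct-7-en-1-yl]-3-methylidene-4-[(2E)-3-methylhexa-2,5-dien-1-yl]oxolan-2-one, via desilylated δ-lactone diol 23 (not isolated)
Conditions: Bu4NF (3 equiv), THF, 0 °C → rt; AcOH quench
Reagents that add atoms: none
Why: Fluoride removes both silyl ethers and the freed C14 oxygen takes over the acyl group (5-exo translactonisation, directly or via the hydroxy carboxylate on acidification) to give the more stable cis-fused α-methylene-γ-butyrolactone; no stereocentre is touched.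

Step 16
Reactants: 24 (4S,5R)-5-[(1R,2S,6S)-1,6-dihydroxy-2,6-dimethyloct-7-en-1-yl]-3-methylidene-4-[(2E)-3-methylhexa-2,5-dien-1-yl]oxolan-2-one
Product: 25 (1R,2S,6S)-6-hydroxy-2,6-dimethyl-1-[(2R,3S)-4-methylidene-3-[(2E)-3-methylhexa-2,5-dien-1-yl]-5-oxooxolan-2-yl]oct-7-en-1-yl acetate
Conditions: Ac2O, pyridine, DMAP (cat.), CH2Cl2, 0 °C
Reagents that add atoms: acetic anhydride, CC(=O)OC(C)=O
Why: Acetylation of the secondary C13 hydroxyl; the tertiary C8 hydroxyl does not react under these conditions.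

Step 17
Reactants: 25 (1R,2S,6S)-6-hydroxy-2,6-dimethyl-1-[(2R,3S)-4-methylidene-3-[(2E)-3-methylhexa-2,5-dien-1-yl]-5-oxooxolan-2-yl]oct-7-en-1-yl acetate
Product: 26 (1S,8S,12S,13R,14R)-13-acetoxy-8-hydroxycembra-3E,6E,15(16)-trien-17,14-olide
Conditions: second-generation Grubbs catalyst RuCl2(=CHPh)(PCy3)(H2IMes) (10 mol%), 1,4-benzoquinone (cat.), toluene (1 mM), 80 °C
Reagents that add atoms: none
Why: Macrocyclic ring-closing metathesis of the terminal skipped-diene vinyl with the vinyl carbinol gives the 14-membered ring; the E olefin is favoured next to the quaternary carbinol, and the E-3,4-olefin rules out a seven-membered closure onto the methylene lactone.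

Step 18
Reactants: 26 (1S,8S,12S,13R,14R)-13-acetoxy-8-hydroxycembra-3E,6E,15(16)-trien-17,14-olide
Product: 27 (1S,3R,4R,8S,12S,13R,14R)-13-acetoxy-3,4-epoxy-8-hydroxycembra-6E,15(16)-dien-17,14-olide (CNP0202356.4)
Conditions: mCPBA (1.05 equiv), NaHCO3, CH2Cl2, −20 → 0 °C
Reagents that add atoms: 3-chloroperoxybenzoic acid, OOC(=O)c1cccc(Cl)c1
Why: Prilezhaev epoxidation of the most electron-rich (trisubstituted) olefin, stereospecific for the E geometry, from the exposed peripheral face of the macrocycle whose conformation is fixed by the existing stereocentres (sense as assumed above).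

**Compound list**
1 | (S)-(+)-linalool | CC(C)=CCC[C@](C)(O)C=C | starting material
2 | (3S)-3,7-dimethyl-3-(triethylsilyloxy)octa-1,6-diene | CC(C)=CCC[C@](C)(O[Si](CC)(CC)CC)C=C | intermediate
3 | (4S)-4-methyl-4-(triethylsilyloxy)hex-5-enal | O=CCC[C@](C)(O[Si](CC)(CC)CC)C=C | intermediate
4 | (4S)-4-methyl-4-(triethylsilyloxy)hex-5-en-1-ol | OCCC[C@](C)(O[Si](CC)(CC)CC)C=C | intermediate
5 | (3S)-6-chloro-3-methyl-3-(triethylsilyloxy)hex-1-ene | ClCCC[C@](C)(O[Si](CC)(CC)CC)C=C | intermediate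
6 | ethyl (S)-lactate | CCOC(=O)[C@H](C)O | starting material
7 | ethyl (2S)-2-(trifluoromethylsulfonyloxy)propanoate | CCOC(=O)[C@H](C)OS(=O)(=O)C(F)(F)F | intermediate
8 | [(4S)-4-methyl-4-(triethylsilyloxy)hex-5-en-1-yl]magnesium chloride | Cl[Mg]CCC[C@](C)(O[Si](CC)(CC)CC)C=C | intermediate
9 | ethyl (2S,6S)-2,6-dimethyl-6-(triethylsilyloxy)oct-7-enoate | CCOC(=O)[C@@H](C)CCC[C@](C)(O[Si](CC)(CC)CC)C=C | intermediate
10 | (2S,6S)-2,6-dimethyl-6-(triethylsilyloxy)oct-7-enal | O=C[C@@H](C)CCC[C@](C)(O[Si](CC)(CC)CC)C=C | intermediate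
11 | allyl tert-butyldimethylsilyl ether | C=CCO[Si](C)(C)C(C)(C)C | starting material
12 | (Z)-3-(tert-butyldimethylsilyloxy)allyllithium | [Li]C/C=C\O[Si](C)(C)C(C)(C)C | intermediate
13 | (Z)-1-(tert-butyldimethylsilyloxy)-3-(tributylstannyl)prop-1-ene | CCCC[Sn](CCCC)(CCCC)C/C=C\O[Si](C)(C)C(C)(C)C | intermediate
14 | (3R,4R,5S,9S)-3-(tert-butyldimethylsilyloxy)-5,9-dimethyl-9-(triethylsilyloxy)undeca-1,10-dien-4-ol | C=C[C@@H](O[Si](C)(C)C(C)(C)C)[C@H](O)[C@@H](C)CCC[C@](C)(O[Si](CC)(CC)CC)C=C | intermediate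
15 | acrylate of 14 | C=C[C@@H](O[Si](C)(C)C(C)(C)C)[C@H](OC(=O)C=C)[C@@H](C)CCC[C@](C)(O[Si](CC)(CC)CC)C=C | intermediate
16 | 2-(hydroxymethyl)prop-2-enoate of 14 | C=C[C@@H](O[Si](C)(C)C(C)(C)C)[C@H](OC(=O)C(=C)CO)[C@@H](C)CCC[C@](C)(O[Si](CC)(CC)CC)C=C | intermediate
17 | (5R,6R)-5-(tert-butyldimethylsilyloxy)-3-(hydroxymethyl)-6-[(2S,6S)-6-methyl-6-(triethylsilyloxy)oct-7-en-2-yl]-5,6-dihydro-2H-pyran-2-one | OCC1=C[C@@H](O[Si](C)(C)C(C)(C)C)[C@@H]([C@@H](C)CCC[C@](C)(O[Si](CC)(CC)CC)C=C)OC1=O | intermediate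
18 | 3-[(ethenyloxy)methyl] analogue of 17 (allyl vinyl ether) | C=COCC1=C[C@@H](O[Si](C)(C)C(C)(C)C)[C@@H]([C@@H](C)CCC[C@](C)(O[Si](CC)(CC)CC)C=C)OC1=O | intermediate
19 | 2-[(4S,5R,6R)-5-(tert-butyldimethylsilyloxy)-3-methylidene-6-[(2S,6S)-6-methyl-6-(triethylsilyloxy)oct-7-en-2-yl]-2-oxooxan-4-yl]acetaldehyde | C=C1[C@H](CC=O)[C@@H](O[Si](C)(C)C(C)(C)C)[C@@H]([C@@H](C)CCC[C@](C)(O[Si](CC)(CC)CC)C=C)OC1=O | intermediate
20 | bromomagnesium alkoxide of the isopropenyl adduct of 19 | C=C1[C@H](CC(O[Mg]Br)C(C)=C)[C@@H](O[Si](C)(C)C(C)(C)C)[C@@H]([C@@H](C)CCC[C@](C)(O[Si](CC)(CC)CC)C=C)OC1=O | intermediate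
21 | methyl carbonate of the isopropenyl adduct of 19 (both carbinol epimers) | C=C1[C@H](CC(OC(=O)OC)C(C)=C)[C@@H](O[Si](C)(C)C(C)(C)C)[C@@H]([C@@H](C)CCC[C@](C)(O[Si](CC)(CC)CC)C=C)OC1=O | intermediate
22 | (4S,5R,6R)-5-(tert-butyldimethylsilyloxy)-3-methylidene-4-[(2E)-3-methylhexa-2,5-dien-1-yl]-6-[(2S,6S)-6-methyl-6-(triethylsilyloxy)oct-7-en-2-yl]oxan-2-one | C=C1[C@H](C/C=C(\C)CC=C)[C@@H](O[Si](C)(C)C(C)(C)C)[C@@H]([C@@H](C)CCC[C@](C)(O[Si](CC)(CC)CC)C=C)OC1=O | intermediate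
23 | (4S,5R,6R)-5-hydroxy-6-[(2S,6S)-6-hydroxy-6-methyloct-7-en-2-yl]-3-methylidene-4-[(2E)-3-methylhexa-2,5-dien-1-yl]oxan-2-one | C=C1[C@H](C/C=C(\C)CC=C)[C@@H](O)[C@@H]([C@@H](C)CCC[C@](C)(O)C=C)OC1=O | intermediate
24 | (4S,5R)-5-[(1R,2S,6S)-1,6-dihydroxy-2,6-dimethyloct-7-en-1-yl]-3-methylidene-4-[(2E)-3-methylhexa-2,5-dien-1-yl]oxolan-2-one | C=C1C(=O)O[C@@H]([C@H](O)[C@@H](C)CCC[C@](C)(O)C=C)[C@H]1C/C=C(\C)CC=C | intermediate
25 | (1R,2S,6S)-6-hydroxy-2,6-dimethyl-1-[(2R,3S)-4-methylidene-3-[(2E)-3-methylhexa-2,5-dien-1-yl]-5-oxooxolan-2-yl]oct-7-en-1-yl acetate | C=C1C(=O)O[C@@H]([C@H](OC(C)=O)[C@@H](C)CCC[C@](C)(O)C=C)[C@H]1C/C=C(\C)CC=C | intermediate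
26 | (1S,8S,12S,13R,14R)-13-acetoxy-8-hydroxycembra-3E,6E,15(16)-trien-17,14-olide | C=C1C(=O)O[C@H]2[C@H](OC(C)=O)[C@@H](C)CCC[C@](C)(O)/C=C/C/C(C)=C/C[C@@H]12 | intermediate
27 | (1S,3R,4R,8S,12S,13R,14R)-13-acetoxy-3,4-epoxy-8-hydroxycembra-6E,15(16)-dien-17,14-olide | C=C1C(=O)O[C@H]2[C@H](OC(C)=O)[C@@H](C)CCC[C@](C)(O)/C=C/C[C@@]3(C)O[C@@H]3C[C@@H]12 | target

**Step count**
Total: 18 steps. Longest linear sequence: 16 steps (1 → 2 → 4 → 5 → 9 → 10 → 14 → 15 → 16 → 17 → 19 → 21 → 22 → 24 → 25 → 26 → 27); steps 4 and 7 are side branches.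

**Three steps most likely to fail**

Step 12 (vinyl transfer and thermal Claisen on a sensitive α-substituted unsaturated lactone). The fallback sets out from 17 and returns at 19. An Eschenmoser–Claisen rearrangement with N,N-dimethylacetamide dimethyl acetal (toluene, 110 °C, no mercury and no separate vinyl ether) gives, with the same facial preference, the N,N-dimethylamide F1. The amide is then reduced chemoselectively to the aldehyde (Tf2O, 2-fluoropyridine, CH2Cl2, −78 → 0 °C; then Et3SiH and aqueous work-up), which is 19.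

Step 13 (Grignard addition beside the Michael-acceptor lactone, with olefin geometry then resting on the π-allyl step). The fallback sets out from 19 and returns at 22. Wittig olefination with the stabilised ylide Ph3P=C(CH3)CHO (toluene, 80 °C) gives the (E)-enal F2. Luche reduction (NaBH4, CeCl3·7H2O, MeOH, −40 °C) gives the (E)-allylic alcohol F3, and ClCO2Me/pyridine gives the primary allylic carbonate F4. The Stille vinylation of step 14 then gives 22, with the olefin geometry fixed before the palladium step.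

Step 18 (facial selectivity of the macrocyclic epoxidation). The fallback sets out from 26 and returns at 27. If the peracid attacks the other face, the product is the (3S,4S)-epoxide F5. Acid-catalysed hydrolysis (cat. HClO4, THF/H2O, 0 °C) opens it at the tertiary carbon C4 with inversion to the (3S,4R)-diol F6. Selective mesylation of the secondary C3 hydroxyl (MsCl, pyridine, 0 °C) gives the mesylate F7. DBU (toluene, rt) then closes the epoxide by attack of the C4 oxygen on C3 with inversion, which gives the (3R,4R)-epoxide 27.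

Further compounds
F1 | step 12 | 2-[(4S,5R,6R)-5-(tert-butyldimethylsilyloxy)-3-methylidene-6-[(2S,6S)-6-methyl-6-(triethylsilyloxy)oct-7-en-2-yl]-2-oxooxan-4-yl]-N,N-dimethylacetamide | C=C1[C@H](CC(=O)N(C)C)[C@@H](O[Si](C)(C)C(C)(C)C)[C@@H]([C@@H](C)CCC[C@](C)(O[Si](CC)(CC)CC)C=C)OC1=O
F2 | step 13 | (2E)-4-[(4S,5R,6R)-5-(tert-butyldimethylsilyloxy)-3-methylidene-6-[(2S,6S)-6-methyl-6-(triethylsilyloxy)oct-7-en-2-yl]-2-oxooxan-4-yl]-2-methylbut-2-enal | C=C1[C@H](C/C=C(\C)C=O)[C@@H](O[Si](C)(C)C(C)(C)C)[C@@H]([C@@H](C)CCC[C@](C)(O[Si](CC)(CC)CC)C=C)OC1=O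
F3 | step 13 | (4S,5R,6R)-5-(tert-butyldimethylsilyloxy)-4-[(2E)-4-hydroxy-3-methylbut-2-en-1-yl]-3-methylidene-6-[(2S,6S)-6-methyl-6-(triethylsilyloxy)oct-7-en-2-yl]oxan-2-one | C=C1[C@H](C/C=C(\C)CO)[C@@H](O[Si](C)(C)C(C)(C)C)[C@@H]([C@@H](C)CCC[C@](C)(O[Si](CC)(CC)CC)C=C)OC1=O
F4 | step 13 | (2E)-4-[(4S,5R,6R)-5-(tert-butyldimethylsilyloxy)-3-methylidene-6-[(2S,6S)-6-methyl-6-(triethylsilyloxy)oct-7-en-2-yl]-2-oxooxan-4-yl]-2-methylbut-2-en-1-yl methyl carbonate | C=C1[C@H](C/C=C(\C)COC(=O)OC)[C@@H](O[Si](C)(C)C(C)(C)C)[C@@H]([C@@H](C)CCC[C@](C)(O[Si](CC)(CC)CC)C=C)OC1=O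
F5 | step 18 | (1S,3S,4S,8S,12S,13R,14R)-13-acetoxy-3,4-epoxy-8-hydroxycembra-6E,15(16)-dien-17,14-olide | C=C1C(=O)O[C@H]2[C@H](OC(C)=O)[C@@H](C)CCC[C@](C)(O)/C=C/C[C@]3(C)O[C@H]3C[C@@H]12
F6 | step 18 | (1S,3S,4R,8S,12S,13R,14R)-13-acetoxy-3,4,8-trihydroxycembra-6E,15(16)-dien-17,14-olide | C=C1C(=O)O[C@H]2[C@H](OC(C)=O)[C@@H](C)CCC[C@](C)(O)/C=C/C[C@@](C)(O)[C@@H](O)C[C@@H]12
F7 | step 18 | 3-O-methanesulfonate of F6 | C=C1C(=O)O[C@H]2[C@H](OC(C)=O)[C@@H](C)CCC[C@](C)(O)/C=C/C[C@@](C)(O)[C@@H](OS(C)(=O)=O)C[C@@H]12
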